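**Retrosynthetic overview**
- The target is epiafzelechin-(4β→6)-epigallocatechin 3,3'-di-O-gallate. The last skeletal bond is upper C4–lower C6, made by Lewis acid coupling of an 8-bromo-capped upper flavan-4-ol with an 8-bromo-blocked, galloylated lower unit; global hydrogenolysis follows.
- Upper ring C is closed at O1–C8a by CuI-catalysed aryl ether formation; ring A enters as an ortho-bromoaryl Grignard reagent that adds to the aldehyde carbon, which becomes C4.
- The strategy rests on the cis pair of upper ring C: C2 (carrying ring B and O1) and C3 (carrying the free OH), joined by the C2–C3 bond. An auxiliary-controlled syn glycolate aldol addition to 4-benzyloxybenzaldehyde makes this bond and both centres.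
- The lower unit comes from (−)-epigallocatechin: a diphenylmethylene ketal desymmetrises ring B, then benzylation, C8 bromination and two galloylations.
- Ring order: upper rings A and B are brought in as arenes, upper ring C is the only ring formed (step 10), and all lower rings come from epigallocatechin.

Key step: step 2

Remark: the upper C4 carbinol (16 to 19) is carried as an epimer mixture because step 18 ionises this centre and resets it, and 3,4,5-tris(benzyloxy)benzoyl chloride (24) is taken as a purchased reagent.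

**Route**

Step 1
Reactants: 1 (S)-4-benzyl-2-oxazolidinone; 2 benzyloxyacetyl chloride
Product: 4 (S)-4-benzyl-3-(benzyloxyacetyl)oxazolidin-2-one, via N-lithio oxazolidinone 3 (not isolated)
Conditions: n-BuLi, THF, −78 °C; then 2, −78 → 0 °C
Reagents that add atoms: none
Why: N-acylation of a lithiated oxazolidinone with an acid chloride is the standard preparation of Evans imides and touches no stereocenter.

Step 2
Reactants: 4 (S)-4-benzyl-3-(benzyloxyacetyl)oxazolidin-2-one; 5 4-benzyloxybenzaldehyde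
Product: 8 syn aldol imide (S)-4-benzyl-3-[(2S,3R)-2-(benzyloxy)-3-(4-benzyloxyphenyl)-3-hydroxypropanoyl]oxazolidin-2-one, via Z dibutylboron enolate 6 (not isolated), via dibutylboron aldolate 7 (not isolated)
Conditions: Bu2BOTf, i-Pr2NEt, CH2Cl2, −78 → 0 °C; then 5, −78 → 0 °C; pH 7 buffer, MeOH, H2O2, 0 °C
Reagents that add atoms: none
Why: Bu2BOTf and i-Pr2NEt turn 4 into the Z boron enolate 6, which adds to 5 through a closed six-membered chair transition state with the aldehyde aryl group equatorial, so the future C2–C3 bond of upper ring C forms with the syn relationship. The closest known reaction is the boron-mediated Evans syn aldol addition of N-glycolyl oxazolidinones to aromatic aldehydes. No ring is closed; one skeletal C–C bond and two stereocenters are made. The relative configuration of the carbinol carbon (future C2) and the benzyloxy-bearing carbon (future C3) comes from the Z enolate geometry, and the absolute configuration comes from the (S)-benzyl group of the auxiliary, which shields one enolate face once the two imide carbonyl dipoles are opposed. The step needs syn over anti and one enolate face over the other; the short B–O bonds of the tight transition state and the auxiliary should secure both, while the electron-rich aldehyde only slows the addition. The imide carbon later becomes C4 and the carbinol oxygen becomes O1 without its C–O bond being broken, so the syn adduct maps onto the 2,3-cis flavan.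

Step 3
Reactants: 8 syn aldol imide
Product: 9 (2S,3R)-2-(benzyloxy)-3-(4-benzyloxyphenyl)-3-hydroxy-N-methoxy-N-methylpropanamide
Conditions: MeNH(OMe)·HCl, Me3Al, CH2Cl2, −20 → 0 °C; aq. KNaC4H4O6 (potassium sodium tartrate)
Reagents that add atoms: N,O-dimethylhydroxylamine hydrochloride, CNOC.Cl
Why: aluminium amide transamidation of an Evans aldol imide (Weinreb amide formation), helped by the free β-hydroxyl, cleaves the exocyclic acyl–N bond without epimerising the α-benzyloxy center and returns the auxiliary.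

Step 4
Reactants: 9 Weinreb amide
Product: 10 (2S,3R)-2-(benzyloxy)-3-(4-benzyloxyphenyl)-3-(tert-butyldimethylsilyloxy)-N-methoxy-N-methylpropanamide
Conditions: TBSOTf, 2,6-lutidine, CH2Cl2, 0 °C
Reagents that add atoms: tert-butyldimethylsilyl triflate, CC(C)(C)[Si](C)(C)OS(=O)(=O)C(F)(F)F
Why: silyl triflate silylation of a secondary benzylic alcohol masks the future O1 oxygen for the hydride and Grignard steps.

Step 5
Reactants: 10 silylated Weinreb amide
Product: 11 (2S,3R)-2-(benzyloxy)-3-(4-benzyloxyphenyl)-3-(tert-butyldimethylsilyloxy)propanal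
Conditions: i-Bu2AlH, THF, −78 °C; aq. KNaC4H4O6
Reagents that add atoms: none
Why: hydride reduction of a Weinreb amide stops at the aldehyde oxidation level at −78 °C, and the crude α-benzyloxy aldehyde is used at once so that the future C3 is not epimerised.

Step 6
Reactants: 12 5-bromoresorcinol
Product: 13 1,3-bis(benzyloxy)-5-bromobenzene
Conditions: BnBr, K2CO3, DMF, rt
Reagents that add atoms: benzyl bromide, BrCc1ccccc1
Why: Williamson etherification of both phenols.

Step 7
Reactants: 13 1,3-bis(benzyloxy)-5-bromobenzene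
Product: 14 1,5-bis(benzyloxy)-3-bromo-2-iodobenzene
Conditions: NIS, CF3CO2H (cat.), MeCN, 0 °C → rt
Reagents that add atoms: N-iodosuccinimide, O=C1CCC(=O)N1I
Why: electrophilic aromatic iodination should go to the position ortho to bromine (para to one benzyloxy group and ortho to the other), which is less hindered than the position between the two benzyloxy groups; the two positions next to bromine are equivalent by symmetry.

Step 8
Reactants: 11 aldehyde; 14 1,5-bis(benzyloxy)-3-bromo-2-iodobenzene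
Product: 16 (1RS,2R,3R)-1-[2-bromo-4,6-bis(benzyloxy)phenyl]-2-(benzyloxy)-3-(4-benzyloxyphenyl)-3-(tert-butyldimethylsilyloxy)propan-1-ol, via 2-bromo-4,6-bis(benzyloxy)phenylmagnesium chloride 15 (not isolated)
Conditions: 14, i-PrMgCl·LiCl, THF, −40 °C; then 11, −78 → −20 °C; aq. NH4Cl
Reagents that add atoms: none
Why: iodine–magnesium exchange is selective for iodine over bromine and gives an ortho-bromoaryl Grignard reagent that is stable below about −20 °C; its addition to the aldehyde attaches ring A at the future C4, whose carbinol configuration is not needed.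

Step 9
Reactants: 16 silyl ether
Product: 17 (1RS,2S,3R)-1-[2-bromo-4,6-bis(benzyloxy)phenyl]-2-(benzyloxy)-3-(4-benzyloxyphenyl)propane-1,3-diol
Conditions: Bu4NF, THF, 0 °C → rt
Reagents that add atoms: none
Why: fluoride desilylation frees the benzylic hydroxyl that becomes O1.

Step 10
Reactants: 17 bromo diol
Product: 18 (2R,3R,4RS)-3,5,7-tris(benzyloxy)-2-(4-benzyloxyphenyl)chroman-4-ol (2,3-cis)
Conditions: CuI (10 mol%), 1,10-phenanthroline (20 mol%), Cs2CO3, toluene, 110 °C, Ar
Reagents that add atoms: none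
Why: copper-catalysed intramolecular Ullmann-type aryl ether formation closes the six-membered ring C at O1–C8a with retention at C2, because the C2–O bond is not broken; the other hydroxyl could only close a four-membered ring and stays free.

Step 11
Reactants: 18 flavan-4-ol
Product: 19 (2R,3R,4RS)-3,5,7-tris(benzyloxy)-2-(4-benzyloxyphenyl)-8-bromochroman-4-ol
Conditions: NBS (1.0 equiv), CH2Cl2, −78 → 0 °C
Reagents that add atoms: N-bromosuccinimide, O=C1CCC(=O)N1Br
Why: electrophilic bromination of 5,7-dialkoxyflavans goes to C8, the less hindered position of ring A; the bromine caps the more nucleophilic ring A position so that the unit cannot alkylate itself there in step 18.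

Step 12
Reactants: 20 (−)-epigallocatechin
Product: 21 3',4'-O-diphenylmethylene-(−)-epigallocatechin
Conditions: Ph2CCl2, K2CO3, MeCN, rt, Ar
Reagents that add atoms: dichlorodiphenylmethane, ClC(Cl)(c1ccccc1)c1ccccc1
Why: ketalisation of a vicinal diphenol can only close the five-membered benzodioxole on two adjacent hydroxyls of ring B, and by the symmetry of that ring both possible pairs give the same compound with one terminal phenol left free.

Step 13
Reactants: 21 ketal
Product: 22 (2R,3R)-5,7,5'-tri-O-benzyl-3',4'-O-diphenylmethylene-epigallocatechin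
Conditions: BnBr (3.3 equiv), K2CO3, DMF, 0 °C → rt, Ar
Reagents that add atoms: benzyl bromide, BrCc1ccccc1
Why: Williamson benzylation with carbonate base alkylates the three phenols and leaves the secondary 3-hydroxyl.

Step 14
Reactants: 22 tribenzyl ketal
Product: 23 (2R,3R)-8-bromo-5,7,5'-tri-O-benzyl-3',4'-O-diphenylmethylene-epigallocatechin
Conditions: NBS (1.0 equiv), CH2Cl2, −78 → 0 °C
Reagents that add atoms: N-bromosuccinimide, O=C1CCC(=O)N1Br
Why: ring A, with three activating oxygens, is brominated at C8 ahead of C6 and of ring B, which leaves C6 as the only nucleophilic ring A position.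

Step 15
Reactants: 23 8-bromo alcohol; 24 3,4,5-tris(benzyloxy)benzoyl chloride
Product: 25 (2R,3R)-8-bromo-5,7,5'-tri-O-benzyl-3',4'-O-diphenylmethylene-epigallocatechin 3-O-[3,4,5-tris(benzyloxy)benzoate]
Conditions: 24 (1.5 equiv), pyridine, DMAP (cat.), CH2Cl2, rt
Reagents that add atoms: none
Why: DMAP-catalysed acylation esterifies the only free hydroxyl, the hindered 3-OH, as is done for 3-O-gallates of benzylated 2,3-cis flavan-3-ols.

Step 16
Reactants: 25 ketal ester
Product: 26 (2R,3R)-8-bromo-5,7,5'-tri-O-benzyl-epigallocatechin 3-O-[3,4,5-tris(benzyloxy)benzoate] (free 3',4'-catechol)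
Conditions: AcOH/H2O (4:1), 1,4-dioxane, 80 °C
Reagents that add atoms: none
Why: acid hydrolysis cleaves the diphenylmethylene ketal through its diaryl-stabilised oxocarbenium ion, while benzyl ethers, the alkyl gallate ester and the aryl bromide should survive.

Step 17
Reactants: 26 catechol; 24 3,4,5-tris(benzyloxy)benzoyl chloride
Product: 27 (2R,3R)-8-bromo-5,7,5'-tri-O-benzyl-epigallocatechin 3,3'-bis-O-[3,4,5-tris(benzyloxy)benzoate] (4'-OH free)
Conditions: 24 (1.0 equiv), i-Pr2NEt, CH2Cl2, −78 → −40 °C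
Reagents that add atoms: none
Why: regioselective monoacylation of an unsymmetrical catechol should take the terminal 3'-hydroxyl, which is less hindered and the more acidic of the two (the middle one sits between the new ester site and the 5'-benzyloxy group), and the remaining flanked phenol should react much more slowly.

Step 18
Reactants: 19 8-bromoflavan-4-ol; 27 lower unit
Product: 29 protected dimer in which upper C4 is bonded β (trans to the 3-benzyloxy group) to lower C6, via 8-bromoflavan-4-yl cation 28 (not isolated)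
Conditions: 19 added slowly to 27 (2.5 equiv, excess recovered), BF3·OEt2, 4 Å molecular sieves, CH2Cl2, −78 → −30 °C
Reagents that add atoms: none
Why: Lewis acid ionisation of the 4-ol gives the benzylic cation stabilised by O1 and the 5- and 7-benzyloxy groups, and Friedel–Crafts capture (the usual flavan-4-yl coupling) can occur on 27 only at C6 because C8 carries bromine; attack from the face opposite the 2-aryl and 3-benzyloxy groups sets the 4β (3,4-trans) center from either epimer of 19.

Step 19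
Reactants: 29 protected dimer
Product: 30 epiafzelechin-(4β→6)-epigallocatechin 3,3'-di-O-gallate (target)
Conditions: H2 (1 atm), Pd(OH)2/C, THF/MeOH/H2O, rt
Reagents that add atoms: none
Why: catalytic hydrogenolysis removes the thirteen benzyl ethers and both aryl bromides, and the unbuffered, slightly acidic medium should keep the 3'-O-galloyl ester from migrating to the neighbouring phenol.

**Compound list**

1 | (S)-4-benzyl-2-oxazolidinone | O=C1N[C@@H](Cc2ccccc2)CO1 | starting material
2 | benzyloxyacetyl chloride | O=C(Cl)COCc1ccccc1 | starting material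
3 | N-lithio-(S)-4-benzyl-2-oxazolidinone (not isolated) | [Li]N1[C@@H](Cc2ccccc2)COC1=O | intermediate
4 | (S)-4-benzyl-3-(benzyloxyacetyl)oxazolidin-2-one | O=C(COCc1ccccc1)N1[C@@H](Cc2ccccc2)COC1=O | intermediate
5 | 4-benzyloxybenzaldehyde | O=Cc1ccc(OCc2ccccc2)cc1 | starting material
6 | Z dibutylboron enolate of 4 (not isolated) | CCCCB(CCCC)O/C(=C\OCc1ccccc1)N1[C@@H](Cc2ccccc2)COC1=O | intermediate
7 | dibutylboron aldolate of 8 (not isolated) | CCCCB(CCCC)O[C@@H]([C@H](OCc1ccccc1)C(=O)N1[C@@H](Cc2ccccc2)COC1=O)c1ccc(OCc2ccccc2)cc1 | intermediate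
8 | (S)-4-benzyl-3-[(2S,3R)-2-(benzyloxy)-3-(4-benzyloxyphenyl)-3-hydroxypropanoyl]oxazolidin-2-one | O=C([C@@H](OCc1ccccc1)[C@H](O)c1ccc(OCc2ccccc2)cc1)N1[C@@H](Cc2ccccc2)COC1=O | intermediate
9 | (2S,3R)-2-(benzyloxy)-3-(4-benzyloxyphenyl)-3-hydroxy-N-methoxy-N-methylpropanamide | CON(C)C(=O)[C@@H](OCc1ccccc1)[C@H](O)c1ccc(OCc2ccccc2)cc1 | intermediate
10 | (2S,3R)-2-(benzyloxy)-3-(4-benzyloxyphenyl)-3-(tert-butyldimethylsilyloxy)-N-methoxy-N-methylpropanamide | CON(C)C(=O)[C@@H](OCc1ccccc1)[C@H](O[Si](C)(C)C(C)(C)C)c1ccc(OCc2ccccc2)cc1 | intermediate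
11 | (2S,3R)-2-(benzyloxy)-3-(4-benzyloxyphenyl)-3-(tert-butyldimethylsilyloxy)propanal | O=C[C@@H](OCc1ccccc1)[C@H](O[Si](C)(C)C(C)(C)C)c1ccc(OCc2ccccc2)cc1 | intermediate
12 | 5-bromoresorcinol | Oc1cc(O)cc(Br)c1 | starting material
13 | 1,3-bis(benzyloxy)-5-bromobenzene | Brc1cc(OCc2ccccc2)cc(OCc2ccccc2)c1 | intermediate
14 | 1,5-bis(benzyloxy)-3-bromo-2-iodobenzene | Brc1cc(OCc2ccccc2)cc(OCc2ccccc2)c1I | intermediate
15 | 2-bromo-4,6-bis(benzyloxy)phenylmagnesium chloride (not isolated) | Cl[Mg]c1c(Br)cc(OCc2ccccc2)cc1OCc1ccccc1 | intermediate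
16 | (1RS,2R,3R)-1-[2-bromo-4,6-bis(benzyloxy)phenyl]-2-(benzyloxy)-3-(4-benzyloxyphenyl)-3-(tert-butyldimethylsilyloxy)propan-1-ol | OC(c1c(Br)cc(OCc2ccccc2)cc1OCc1ccccc1)[C@@H](OCc1ccccc1)[C@H](O[Si](C)(C)C(C)(C)C)c1ccc(OCc2ccccc2)cc1 | intermediate
17 | (1RS,2S,3R)-1-[2-bromo-4,6-bis(benzyloxy)phenyl]-2-(benzyloxy)-3-(4-benzyloxyphenyl)propane-1,3-diol | OC(c1c(Br)cc(OCc2ccccc2)cc1OCc1ccccc1)[C@@H](OCc1ccccc1)[C@H](O)c1ccc(OCc2ccccc2)cc1 | intermediate
18 | (2R,3R,4RS)-3,5,7-tris(benzyloxy)-2-(4-benzyloxyphenyl)chroman-4-ol | OC1c2c(OCc3ccccc3)cc(OCc3ccccc3)cc2O[C@H](c2ccc(OCc3ccccc3)cc2)[C@@H]1OCc1ccccc1 | intermediate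
19 | (2R,3R,4RS)-3,5,7-tris(benzyloxy)-2-(4-benzyloxyphenyl)-8-bromochroman-4-ol | OC1c2c(OCc3ccccc3)cc(OCc3ccccc3)c(Br)c2O[C@H](c2ccc(OCc3ccccc3)cc2)[C@@H]1OCc1ccccc1 | intermediate
20 | (−)-epigallocatechin | Oc1cc([C@H]2Oc3cc(O)cc(O)c3C[C@H]2O)cc(O)c1O | starting material
21 | 3',4'-O-diphenylmethylene-(−)-epigallocatechin | Oc1cc([C@H]2Oc3cc(O)cc(O)c3C[C@H]2O)cc2OC(c3ccccc3)(c3ccccc3)Oc12 | intermediate
22 | (2R,3R)-5,7,5'-tri-O-benzyl-3',4'-O-diphenylmethylene-epigallocatechin | c1ccccc1COc1cc([C@H]2Oc3cc(OCc4ccccc4)cc(OCc4ccccc4)c3C[C@H]2O)cc2OC(c3ccccc3)(c3ccccc3)Oc12 | intermediate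
23 | (2R,3R)-8-bromo-5,7,5'-tri-O-benzyl-3',4'-O-diphenylmethylene-epigallocatechin | c1ccccc1COc1cc([C@H]2Oc3c(Br)c(OCc4ccccc4)cc(OCc4ccccc4)c3C[C@H]2O)cc2OC(c3ccccc3)(c3ccccc3)Oc12 | intermediate
24 | 3,4,5-tris(benzyloxy)benzoyl chloride | O=C(Cl)c1cc(OCc2ccccc2)c(OCc2ccccc2)c(OCc2ccccc2)c1 | starting material
25 | (2R,3R)-8-bromo-5,7,5'-tri-O-benzyl-3',4'-O-diphenylmethylene-epigallocatechin 3-O-[3,4,5-tris(benzyloxy)benzoate] | c1ccccc1COc1cc([C@H]2Oc3c(Br)c(OCc4ccccc4)cc(OCc4ccccc4)c3C[C@H]2OC(=O)c2cc(OCc3ccccc3)c(OCc3ccccc3)c(OCc3ccccc3)c2)cc2OC(c3ccccc3)(c3ccccc3)Oc12 | intermediate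
26 | (2R,3R)-8-bromo-5,7,5'-tri-O-benzyl-epigallocatechin 3-O-[3,4,5-tris(benzyloxy)benzoate], 3',4'-OH free | c1ccccc1COc1cc([C@H]2Oc3c(Br)c(OCc4ccccc4)cc(OCc4ccccc4)c3C[C@H]2OC(=O)c2cc(OCc3ccccc3)c(OCc3ccccc3)c(OCc3ccccc3)c2)cc(O)c1O | intermediate
27 | (2R,3R)-8-bromo-5,7,5'-tri-O-benzyl-epigallocatechin 3,3'-bis-O-[3,4,5-tris(benzyloxy)benzoate], 4'-OH free | c1ccccc1COc1cc([C@H]2Oc3c(Br)c(OCc4ccccc4)cc(OCc4ccccc4)c3C[C@H]2OC(=O)c2cc(OCc3ccccc3)c(OCc3ccccc3)c(OCc3ccccc3)c2)cc(OC(=O)c2cc(OCc3ccccc3)c(OCc3ccccc3)c(OCc3ccccc3)c2)c1O | intermediate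
28 | (2R,3R)-3,5,7-tris(benzyloxy)-2-(4-benzyloxyphenyl)-8-bromochroman-4-yl cation (not isolated) | [CH+]1c2c(OCc3ccccc3)cc(OCc3ccccc3)c(Br)c2O[C@H](c2ccc(OCc3ccccc3)cc2)[C@@H]1OCc1ccccc1 | intermediate
29 | protected dimer: upper (2R,3R)-3,5,7-tris(benzyloxy)-2-(4-benzyloxyphenyl)-8-bromochroman-4-yl unit bonded through C4 (β, trans to 3-OBn) to C6 of 27 | c1ccccc1COc1cc([C@H]2Oc3c(Br)c(OCc4ccccc4)c([C@H]4c5c(OCc6ccccc6)cc(OCc6ccccc6)c(Br)c5O[C@H](c5ccc(OCc6ccccc6)cc5)[C@@H]4OCc4ccccc4)c(OCc4ccccc4)c3C[C@H]2OC(=O)c2cc(OCc3ccccc3)c(OCc3ccccc3)c(OCc3ccccc3)c2)cc(OC(=O)c2cc(OCc3ccccc3)c(OCc3ccccc3)c(OCc3ccccc3)c2)c1O | intermediate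
30 | epiafzelechin-(4β→6)-epigallocatechin 3,3'-di-O-gallate (CNP0290965.1) | O=C(Oc1cc([C@H]2Oc3cc(O)c([C@H]4c5c(O)cc(O)cc5O[C@H](c5ccc(O)cc5)[C@@H]4O)c(O)c3C[C@H]2OC(=O)c2cc(O)c(O)c(O)c2)cc(O)c1O)c1cc(O)c(O)c(O)c1 | target

**Step count**
Total: 19 steps. Longest linear sequence: 11 steps (steps 1–5, 8–11, 18, 19). The aryl iodide takes 2 steps (6, 7) and the lower unit 6 steps (12–17).

**Steps most likely to fail**

Step 18 (interflavan coupling). The cation may be captured too slowly at the hindered, bromine-deactivated C6 of 27. It would then alkylate C6 of a second molecule of 19 (oligomerisation) or lose the C3 proton to a flav-3-ene. The fallback sets out from 18 and removes every nucleophilic position from the electrophile. Bromination of both free ring A positions (NBS, 2.1 equiv, CH2Cl2, −40 → 0 °C) should give (2R,3R,4RS)-3,5,7-tris(benzyloxy)-2-(4-benzyloxyphenyl)-6,8-dibromochroman-4-ol F1. Treated with BF3·OEt2 or Me3SiOTf in the presence of 27, it ionises to the 6,8-dibromoflavan-4-yl cation F2. This cation has only one possible C–C bond to form, so it can be regenerated at −20 → 0 °C until it is captured, giving the tribromo protected dimer F3. Hydrogenolysis as in step 19, with three C–Br bonds to cleave, returns to the route at 30.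

Step 17 (regioselective esterification of the catechol). Acylation may occur at the middle 4'-oxygen, or on both oxygens, or the acyl group may migrate between the two catechol oxygens under the basic conditions. The fallback sets out from 26 and replaces kinetic discrimination by thermodynamic control. Acylation with 24, Et3N and DMAP at rt without regard to site gives a mixture of 27 and the 4'-O-ester with free 3'-OH, F4. Prolonged exposure of the mixture to catalytic Et3N in CH2Cl2 lets the ester move between the neighbouring oxygens through the five-membered orthoacid intermediate, which should favour the less crowded terminal ester. Chromatography and resubmission of recovered F4 to the same equilibration return to the route at 27.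

Step 10 (copper-catalysed ring closure). The copper alkoxide of the secondary benzylic alcohol may lose a β-hydride (ketone formation and hydrodebromination), or the free 1,3-diol may bind copper and stall turnover. The fallback sets out from aldehyde 11 and closes the same O1–C8a bond by SNAr on an aryl fluoride, again without breaking the C2–O bond. 1,3,5-Trifluorobenzene and BnONa (2 equiv, N-methylpyrrolidone) give 1,3-bis(benzyloxy)-5-fluorobenzene F5. NIS with catalytic CF3CO2H gives 1,5-bis(benzyloxy)-3-fluoro-2-iodobenzene F6. Exchange with i-PrMgCl·LiCl (THF, −40 °C) gives 2-fluoro-4,6-bis(benzyloxy)phenylmagnesium chloride F7, which adds to 11 to give the fluoro carbinol F8. Bu4NF gives the fluoro diol F9. KH in DMF (0 °C → rt) then displaces fluoride intramolecularly and returns to the route at 18.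

**Further compounds**

F1 | step 18 | (2R,3R,4RS)-3,5,7-tris(benzyloxy)-2-(4-benzyloxyphenyl)-6,8-dibromochroman-4-ol | OC1c2c(OCc3ccccc3)c(Br)c(OCc3ccccc3)c(Br)c2O[C@H](c2ccc(OCc3ccccc3)cc2)[C@@H]1OCc1ccccc1
F2 | step 18 | (2R,3R)-3,5,7-tris(benzyloxy)-2-(4-benzyloxyphenyl)-6,8-dibromochroman-4-yl cation | [CH+]1c2c(OCc3ccccc3)c(Br)c(OCc3ccccc3)c(Br)c2O[C@H](c2ccc(OCc3ccccc3)cc2)[C@@H]1OCc1ccccc1
F3 | step 18 | tribromo protected dimer (29 with an additional bromine at upper C6) | c1ccccc1COc1cc([C@H]2Oc3c(Br)c(OCc4ccccc4)c([C@H]4c5c(OCc6ccccc6)c(Br)c(OCc6ccccc6)c(Br)c5O[C@H](c5ccc(OCc6ccccc6)cc5)[C@@H]4OCc4ccccc4)c(OCc4ccccc4)c3C[C@H]2OC(=O)c2cc(OCc3ccccc3)c(OCc3ccccc3)c(OCc3ccccc3)c2)cc(OC(=O)c2cc(OCc3ccccc3)c(OCc3ccccc3)c(OCc3ccccc3)c2)c1O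
F4 | step 17 | (2R,3R)-8-bromo-5,7,5'-tri-O-benzyl-epigallocatechin 3,4'-bis-O-[3,4,5-tris(benzyloxy)benzoate], 3'-OH free | c1ccccc1COc1cc([C@H]2Oc3c(Br)c(OCc4ccccc4)cc(OCc4ccccc4)c3C[C@H]2OC(=O)c2cc(OCc3ccccc3)c(OCc3ccccc3)c(OCc3ccccc3)c2)cc(O)c1OC(=O)c1cc(OCc2ccccc2)c(OCc2ccccc2)c(OCc2ccccc2)c1
F5 | step 10 | 1,3-bis(benzyloxy)-5-fluorobenzene | Fc1cc(OCc2ccccc2)cc(OCc2ccccc2)c1
F6 | step 10 | 1,5-bis(benzyloxy)-3-fluoro-2-iodobenzene | Fc1cc(OCc2ccccc2)cc(OCc2ccccc2)c1I
F7 | step 10 | 2-fluoro-4,6-bis(benzyloxy)phenylmagnesium chloride | Cl[Mg]c1c(F)cc(OCc2ccccc2)cc1OCc1ccccc1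
F8 | step 10 | 1-[2-fluoro-4,6-bis(benzyloxy)phenyl]-2-(benzyloxy)-3-(4-benzyloxyphenyl)-3-(tert-butyldimethylsilyloxy)propan-1-ol, C1 epimers | OC(c1c(F)cc(OCc2ccccc2)cc1OCc1ccccc1)[C@@H](OCc1ccccc1)[C@H](O[Si](C)(C)C(C)(C)C)c1ccc(OCc2ccccc2)cc1
F9 | step 10 | 1-[2-fluoro-4,6-bis(benzyloxy)phenyl]-2-(benzyloxy)-3-(4-benzyloxyphenyl)propane-1,3-diol, C1 epimers | OC(c1c(F)cc(OCc2ccccc2)cc1OCc1ccccc1)[C@@H](OCc1ccccc1)[C@H](O)c1ccc(OCc2ccccc2)cc1
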